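The bond formed in the key step is C2–C3: the ketone α‑CH2 to the O–CH bridgehead of ring A.

**Strategy.** The route rests on the β‑alkoxy ketone hidden in ring A, the 6‑oxabicyclo[3.2.1]octan‑3‑one: the ether carbon C3 (O–CH of the tetrahydrofuran ring) lies β to the ketone C1, so the bond from the ketone α‑CH2 (C2) to C3 is an enol silane/oxocarbenium (Mukaiyama‑type) closure. In one operation the key step ionises a tetrahydrofuran lactol at C3 and lets a silyl enol ether on the neighbouring spiro carbon C10 close the cyclohexanone, fixing C3 through the bridge. The precursor, a 3,3‑dimethyltetrahydrofuran‑2‑ol bearing the quaternary C10, comes from a chiral butenolide; the lactone and cyclohexane rings follow by an ester‑tethered intramolecular Diels–Alder reaction.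

Key step: step 9

Numbering used below (target atoms): C1 ring A ketone, C2 its CH2, C3 the O–CH bridgehead, C4 the CMe2, C5 the other bridgehead CH, C6 the OCH2 of the ether bridge, C7 the lactone carbonyl, C8 the CH bearing it, C9 the adjacent ring‑fusion CH, C10 the spiro carbon, C11/C12 the ring CH2 groups next to C9, C13 the CH bearing the acrylic acid, C14 the CH2 between C13 and C8, C20 the lactone OCH2.

Assumption: (5S)‑5‑(d‑menthyloxy)furan‑2(5H)‑one (1), the enantiomer of the common l‑menthyl reagent, is taken as purchasable.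

## Route

Step 1
Reactants: 1 (5S)‑5‑(d‑menthyloxy)furan‑2(5H)‑one; 2 isobutyronitrile
Product: 3 trans Michael adduct, 2‑[(2S,3R)‑2‑(d‑menthyloxy)‑5‑oxooxolan‑3‑yl]‑2‑methylpropanenitrile
Conditions: 2, LiN(iPr)2, THF, –78 °C; then 1, –78 °C; AcOH quench
Reagents that add atoms: none
Why: Michael addition of the lithiated nitrile to the butenolide should occur anti to the 5‑menthyloxy group (auxiliary control), which sets target C5; the fully substituted carbanion favours 1,4‑ over 1,2‑addition.

Step 2
Reactants: 3 trans Michael adduct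
Product: 4 (R)‑2‑methyl‑2‑(5‑oxooxolan‑3‑yl)propanenitrile
Conditions: NaBH4, KOH, EtOH/H2O, 0 °C to rt; then 2 M HCl
Reagents that add atoms: KOH/water (the hydroxide oxygen can end up as the lactone carbonyl oxygen after ring opening and relactonisation), [K+].[OH-]
Why: Saponification opens the pseudo‑ester to the aldehyde carboxylate with loss of menthol, NaBH4 reduces the aldehyde as it forms (so the adjacent stereocentre is not epimerised) and acid relactonises.

Step 3
Reactants: 4 lactone nitrile
Product: 5 2‑[(3R,4R)‑4‑acetyl‑5‑oxooxolan‑3‑yl]‑2‑methylpropanenitrile (acetyl trans to the cyanoisopropyl group)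
Conditions: LiN(SiMe3)2 (2.2 equiv), THF, –78 °C; 1‑acetylimidazole; AcOH quench
Reagents that add atoms: 1‑acetylimidazole, CC(=O)n1ccnc1
Why: Crossed Claisen condensation (C‑acylation) of the lactone enolate, the second equivalent of base holding the β‑keto lactone as its enolate; the new centre is labile and is overwritten in step 4.

Step 4
Reactants: 5 α‑acetyl lactone
Product: 6 2‑[(3S,4R)‑4‑acetyl‑4‑(hydroxymethyl)‑5‑oxooxolan‑3‑yl]‑2‑methylpropanenitrile (CH2OH trans, acetyl cis to the cyanoisopropyl group)
Conditions: aq. CH2O, KHCO3 (cat.), THF, rt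
Reagents that add atoms: formaldehyde, C=O
Why: Base‑catalysed aldol hydroxymethylation of the β‑keto lactone; formaldehyde should add to the enolate face anti to the bulky tert‑alkyl group on the adjacent carbon, which sets the quaternary C10 with C20 trans and the acetyl group (C1, C2) cis to the C4 unit.

Step 5
Reactants: 6 hydroxymethyl keto lactone
Product: 7 bis‑silyl compound (C20 TBS ether and TBS enol ether of the methyl ketone)
Conditions: TBSOTf (2.5 equiv), Et3N, CH2Cl2, –78 to 0 °C
Reagents that add atoms: tert‑butyldimethylsilyl triflate, CC(C)(C)[Si](C)(C)OS(=O)(=O)C(F)(F)F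
Why: Silylation of the alcohol and soft enolisation of the methyl ketone, whose CH3 is the only enolisable position because C10 is quaternary; the enol silane protects the ketone and is the nucleophile of step 9.

Step 6
Reactants: 7 bis‑silyl lactone
Product: 8 lactol at C9 (both anomers)
Conditions: iBu2AlH (1.1 equiv), toluene, –78 °C; aq. KNa tartrate
Reagents that add atoms: none
Why: Hydride reduction of a γ‑lactone to the lactol, which at –78 °C should be much faster than attack on the nitrile at a fully substituted carbon; silyl groups are inert.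

Step 7
Reactants: 8 C9 lactol
Product: 9 (E)‑vinyl iodide with free C6 hydroxyl
Conditions: CrCl2, CHI3, THF/1,4‑dioxane, 0 °C to rt
Reagents that add atoms: iodoform, IC(I)I
Why: Takai olefination of the lactol through its open aldehyde form should give the (E)‑iodoalkene (C9=C11) and releases the C6 hydroxyl.

Step 8
Reactants: 9 vinyl iodide alcohol
Product: 11 lactol at C3 (4‑substituted 3,3‑dimethyloxolan‑2‑ol; both anomers), via hydroxy aldehyde 10 (not isolated)
Conditions: iBu2AlH (2.5 equiv), CH2Cl2, –78 to –30 °C; aq. KNa tartrate, then pH 5 buffer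
Reagents that add atoms: water, O
Why: Reduction of the nitrile to the aldimine–alane and hydrolysis give the neopentyl aldehyde, which should close onto the C6 hydroxyl to the five‑membered lactol (gem‑dimethyl effect); enol silane and vinyl iodide are untouched.

Step 9
Reactants: 11 C3 lactol
Product: 13 2‑[(E)‑2‑iodoethenyl]‑2‑{[(tert‑butyldimethylsilyl)oxy]methyl}‑8,8‑dimethyl‑6‑oxabicyclo[3.2.1]octan‑3‑one, via O‑trimethylsilyl lactol 12 (not isolated)
Conditions: TMSOTf (1.3 equiv), 2,6‑di‑tert‑butyl‑4‑methylpyridine, CH2Cl2, –78 to –30 °C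
Reagents that add atoms: none
Why: TMSOTf silylates the lactol hydroxyl (the hindered pyridine takes up TfOH) to give 12, which is ionised to the five‑membered cyclic oxocarbenium ion (O6=C3); C2 of the TBS enol ether held on C10 adds to C3, and loss of the silyl group from oxygen gives the ketone. The closest known reaction type is the silyl triflate‑mediated Mukaiyama‑type addition of an enol silane to an acetal‑ or lactol‑derived oxocarbenium ion (as in C‑glycosylation of lactols), here intramolecular. Ring A is closed in the 6‑(enolendo)‑exo‑trig mode through a chair, so the monocyclic tetrahydrofuran becomes the 6‑oxabicyclo[3.2.1]octan‑3‑one. The only new stereocentre, C3, is dictated by the tether: C2 can reach the oxocarbenium carbon only on the face cis to the C5–C10 bond, so the bridge forms with the required configuration while C5 and C10 are carried through unchanged. The step needs C–C bond formation at C2 before protodesilylation; this is secured by the acid scavenger, by the low temperature at which the vinyl iodide and the primary TBS ether are inert, by C10 being quaternary (C2 is the sole nucleophilic carbon), and by the absence of any other aldehyde‑level electrophile.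

Step 10
Reactants: 13 bicyclic vinyl iodide; 14 methyl vinyl ketone
Product: 15 (1E,3E)‑dienone (5‑oxohexa‑1,3‑dienyl group on C10)
Conditions: Pd(OAc)2 (5 mol %), Bu4NCl, NaHCO3, DMF, 40 °C
Reagents that add atoms: none
Why: Heck reaction of the alkenyl iodide with the enone; syn insertion and syn β‑hydride elimination should give the (E,E)‑dienone with retention of the iodoalkene geometry.

Step 11
Reactants: 15 dienone silyl ether
Product: 16 C20 alcohol
Conditions: HF·pyridine, pyridine/THF, 0 °C to rt
Reagents that add atoms: none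
Why: Fluoride cleavage of the primary TBS ether under buffered conditions that leave the β‑alkoxy ketone and the dienone intact.

Step 12
Reactants: 16 C20 alcohol
Product: 17 acrylate ester
Conditions: acryloyl chloride, Et3N, CH2Cl2, –20 °C
Reagents that add atoms: acryloyl chloride, C=CC(=O)Cl
Why: Acylation of the neopentyl alcohol installs the dienophile on the future lactone tether.

Step 13
Reactants: 17 acrylate ester
Product: 18 Diels–Alder adduct (cis‑fused δ‑lactone; C11=C12 alkene; acetyl at C13 cis to C10)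
Conditions: BHT (cat.), 1,2‑dichlorobenzene (0.005 M), 160 °C
Reagents that add atoms: none
Why: Thermal intramolecular Diels–Alder reaction through the ester tether: the endo arrangement of the tether carbonyl should give the cis ring fusion (C8, C9), the diene should add on the face that puts H9 next to the bulky C5 side of C10 and C11 next to the flat C1 carbonyl (C9 relative to C10), and the (E,E)‑diene places the acetyl group cis to C10, which step 14 corrects.

Step 14
Reactants: 18 Diels–Alder adduct
Product: 20 saturated keto lactone with the C13 acetyl trans to C10, via cis-acetyl keto lactone 19 (not isolated)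
Conditions: H2 (1 atm), Pd/C, EtOAc, rt; filter; then DBU (cat.), toluene, rt
Reagents that add atoms: none
Why: Hydrogenation removes the only C=C, and base epimerisation α to the methyl ketone moves the axial acetyl group (1,3‑diaxial to C7) to the equatorial, thermodynamic position, setting C13; C8, α to the less acidic lactone, should not be enolised by DBU.

Step 15
Reactants: 20 trans‑acetyl keto lactone
Product: 21 isopropenyl compound
Conditions: Ph3PCH3Br, KOtBu, THF, 0 °C; then 20, 0 °C
Reagents that add atoms: methyltriphenylphosphonium bromide, C[P+](c1ccccc1)(c1ccccc1)c1ccccc1.[Br-]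
Why: Wittig methylenation should take the unhindered methyl ketone in preference to the ring ketone flanked by quaternary C10, and leaves the lactone alone.

Step 16
Reactants: 21 isopropenyl compound
Product: 23 α‑substituted acrolein, via allylic alcohol 22 (not isolated)
Conditions: SeO2 (cat.), tBuOOH, CH2Cl2, rt; then Dess–Martin periodinane
Reagents that add atoms: SeO2 (oxygen transfer agent), O=[Se]=O; tert‑butyl hydroperoxide (terminal oxidant), CC(C)(C)OO
Why: Allylic oxidation of the isopropenyl methyl group by the ene/[2,3]‑sigmatropic pathway (CH3 preferred over the ring CH), followed by oxidation of the allylic alcohol so that alcohol and any enal converge.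

Step 17
Reactants: 23 enal
Product: 24 CNP0268721.1 (target)
Conditions: NaClO2, NaH2PO4, 2‑methyl‑2‑butene, tBuOH/H2O, rt
Reagents that add atoms: sodium chlorite, [Na+].[O-]Cl=O
Why: Pinnick oxidation converts the enal into the acrylic acid without touching the ketone, the lactone or the 1,1‑disubstituted alkene.

## Compound list

1 | (5S)‑5‑{[(1S,2R,5S)‑2‑isopropyl‑5‑methylcyclohexyl]oxy}furan‑2(5H)‑one | O=C1C=C[C@@H](O[C@@H]2[C@@H](C(C)C)CC[C@H](C)C2)O1 | starting material
2 | isobutyronitrile | CC(C)C#N | starting material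
3 | 2‑[(2S,3R)‑2‑{[(1S,2R,5S)‑2‑isopropyl‑5‑methylcyclohexyl]oxy}‑5‑oxooxolan‑3‑yl]‑2‑methylpropanenitrile (2,3‑trans) | N#CC(C)(C)[C@@H]1[C@@H](O[C@@H]2[C@@H](C(C)C)CC[C@H](C)C2)OC(=O)C1 | intermediate
4 | (R)‑2‑methyl‑2‑(5‑oxooxolan‑3‑yl)propanenitrile | N#CC(C)(C)[C@@H]1COC(=O)C1 | intermediate
5 | 2‑[(3R,4R)‑4‑acetyl‑5‑oxooxolan‑3‑yl]‑2‑methylpropanenitrile (trans; keto form) | N#CC(C)(C)[C@@H]1COC(=O)[C@H]1C(C)=O | intermediate
6 | 2‑[(3S,4R)‑4‑acetyl‑4‑(hydroxymethyl)‑5‑oxooxolan‑3‑yl]‑2‑methylpropanenitrile | N#CC(C)(C)[C@@H]1COC(=O)[C@]1(CO)C(C)=O | intermediate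
7 | 2‑[(3S,4R)‑4‑{1‑[(tert‑butyldimethylsilyl)oxy]ethenyl}‑4‑{[(tert‑butyldimethylsilyl)oxy]methyl}‑5‑oxooxolan‑3‑yl]‑2‑methylpropanenitrile | N#CC(C)(C)[C@@H]1COC(=O)[C@]1(CO[Si](C)(C)C(C)(C)C)C(=C)O[Si](C)(C)C(C)(C)C | intermediate
8 | lactol of 7 (5‑hydroxyoxolane, both anomers; ring stereocentres as in 7) | N#CC(C)(C)[C@@H]1COC(O)[C@]1(CO[Si](C)(C)C(C)(C)C)C(=C)O[Si](C)(C)C(C)(C)C | intermediate
9 | (5E)‑4‑{1‑[(tert‑butyldimethylsilyl)oxy]ethenyl}‑4‑{[(tert‑butyldimethylsilyl)oxy]methyl}‑3‑(hydroxymethyl)‑6‑iodo‑2,2‑dimethylhex‑5‑enenitrile (C3, C4 = target C5, C10) | N#CC(C)(C)[C@H](CO)[C@@](/C=C/I)(CO[Si](C)(C)C(C)(C)C)C(=C)O[Si](C)(C)C(C)(C)C | intermediate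
10 | the corresponding hex‑5‑enal (nitrile carbon as CHO; open form of 11) | O=CC(C)(C)[C@H](CO)[C@@](/C=C/I)(CO[Si](C)(C)C(C)(C)C)C(=C)O[Si](C)(C)C(C)(C)C | intermediate (not isolated)
11 | 4‑[(4E)‑2‑[(tert‑butyldimethylsilyl)oxy]‑3‑{[(tert‑butyldimethylsilyl)oxy]methyl}‑5‑iodopenta‑1,4‑dien‑3‑yl]‑3,3‑dimethyloxolan‑2‑ol (both anomers) | CC1(C)C(O)OC[C@@H]1[C@@](/C=C/I)(CO[Si](C)(C)C(C)(C)C)C(=C)O[Si](C)(C)C(C)(C)C | intermediate
12 | O‑trimethylsilyl ether of lactol 11 | CC1(C)C(O[Si](C)(C)C)OC[C@@H]1[C@@](/C=C/I)(CO[Si](C)(C)C(C)(C)C)C(=C)O[Si](C)(C)C(C)(C)C | intermediate (not isolated)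
13 | 2‑{[(tert‑butyldimethylsilyl)oxy]methyl}‑2‑[(E)‑2‑iodoethenyl]‑8,8‑dimethyl‑6‑oxabicyclo[3.2.1]octan‑3‑one (CH2O group on the face opposite the O–CH2 bridge, alkenyl group on the face of that bridge) | CC(C)(C)[Si](C)(C)OC[C@@]1(/C=C/I)C(=O)C[C@@H]2OC[C@H]1C2(C)C | intermediate
14 | methyl vinyl ketone (but‑3‑en‑2‑one) | CC(=O)C=C | starting material
15 | 2‑{[(tert‑butyldimethylsilyl)oxy]methyl}‑8,8‑dimethyl‑2‑[(1E,3E)‑5‑oxohexa‑1,3‑dien‑1‑yl]‑6‑oxabicyclo[3.2.1]octan‑3‑one | CC(C)(C)[Si](C)(C)OC[C@@]1(/C=C/C=C/C(C)=O)C(=O)C[C@@H]2OC[C@H]1C2(C)C | intermediate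
16 | 2‑(hydroxymethyl)‑8,8‑dimethyl‑2‑[(1E,3E)‑5‑oxohexa‑1,3‑dien‑1‑yl]‑6‑oxabicyclo[3.2.1]octan‑3‑one | OC[C@@]1(/C=C/C=C/C(C)=O)C(=O)C[C@@H]2OC[C@H]1C2(C)C | intermediate
17 | acrylate ester of 16 | C=CC(=O)OC[C@@]1(/C=C/C=C/C(C)=O)C(=O)C[C@@H]2OC[C@H]1C2(C)C | intermediate
18 | Diels–Alder adduct: target skeleton with C11=C12 and an acetyl group at C13 cis to C10 (H8/H9 cis) | CC(=O)[C@H]1C=C[C@@H]2[C@H](C1)C(=O)OC[C@]21C(=O)C[C@@H]2OC[C@H]1C2(C)C | intermediate
19 | 11,12‑dihydro derivative of 18 (acetyl still cis to C10) | CC(=O)[C@H]1CC[C@@H]2[C@H](C1)C(=O)OC[C@]21C(=O)C[C@@H]2OC[C@H]1C2(C)C | intermediate (not isolated)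
20 | C13 epimer of 19 (acetyl trans to C10, equatorial) | CC(=O)[C@@H]1CC[C@@H]2[C@H](C1)C(=O)OC[C@]21C(=O)C[C@@H]2OC[C@H]1C2(C)C | intermediate
21 | isopropenyl analogue (C13–C(CH3)=CH2) | C=C(C)[C@@H]1CC[C@@H]2[C@H](C1)C(=O)OC[C@]21C(=O)C[C@@H]2OC[C@H]1C2(C)C | intermediate
22 | allylic alcohol (C13–C(=CH2)CH2OH) | C=C(CO)[C@@H]1CC[C@@H]2[C@H](C1)C(=O)OC[C@]21C(=O)C[C@@H]2OC[C@H]1C2(C)C | intermediate (not isolated)
23 | enal (C13–C(=CH2)CHO) | C=C(C=O)[C@@H]1CC[C@@H]2[C@H](C1)C(=O)OC[C@]21C(=O)C[C@@H]2OC[C@H]1C2(C)C | intermediate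
24 | CNP0268721.1 | C=C(C(=O)O)[C@@H]1CC[C@@H]2[C@H](C1)C(=O)OC[C@]21C(=O)C[C@@H]2OC[C@H]1C2(C)C | target

Total step count: 17. Longest linear sequence: 17 steps (1 to 24).

## Steps most likely to fail

**Step 13.** The cycloaddition may be too slow, because an electron‑poor dienone must react with an acrylate through an ester tether that has to adopt its less favoured conformation; polymerisation then competes, and the endo/exo or facial selectivity may be incomplete. Fallback: alcohol 16 would be esterified with propiolic acid (DCC, CH2Cl2, –20 °C) to the propiolate ester F1. The alkynoate is sterically less demanding and has no endo/exo issue. Its intramolecular Diels–Alder reaction (toluene, 110 °C) would give the cyclohexa‑1,4‑diene lactone F2. Hydrogenation (H2, Pd/C) from the open face that carries H9 and H13 would saturate both ring alkenes and set C8 cis to C9, giving 19. Epimerisation with DBU as in step 14 returns to the route at 20.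

**Step 9.** The enol silane may be protodesilylated before the C–C bond forms, or closure may be slow because C20 and one C4 methyl group become 1,3‑diaxial. Fallback: lactol 11 would be treated with K2CO3 in MeOH (40 °C), which cleaves the enol silane to the methyl ketone lactol F3. Under the same conditions the methyl ketone should undergo intramolecular aldol condensation with the aldehyde form of the lactol to the 4,4‑dimethylcyclohex‑2‑enone F4. Its C6 hydroxyl then adds to the enone (intramolecular oxa‑Michael addition) to give 13, where the route is rejoined.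

**Step 7.** The olefination may stall because the hindered lactol next to a quaternary carbon releases little free aldehyde, and the chromium salts may erode the enol silane. Fallback: Wittig methylenation of lactol 8 (Ph3PCH3Br, KOtBu, THF) would give the vinyl alcohol F5. Reduction of the nitrile as in step 8 would give the lactol F6, and cyclisation as in step 9 the vinyl keto ether F7. A Heck reaction of F7 with (E)‑4‑iodobut‑3‑en‑2‑one (Pd(OAc)2, Ag2CO3, DMF) would then give dienone 15, where the route is rejoined; the alkenylpalladium species adds to the terminal carbon and β‑hydride elimination is possible only from C11.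

## Further compounds

F1 | step 13 | propiolate ester of 16 | C#CC(=O)OC[C@@]1(/C=C/C=C/C(C)=O)C(=O)C[C@@H]2OC[C@H]1C2(C)C
F2 | step 13 | cyclohexa‑1,4‑diene lactone (C8=C14 and C11=C12; acetyl at C13 cis to C10) | CC(=O)[C@H]1C=C[C@@H]2C(=C1)C(=O)OC[C@]21C(=O)C[C@@H]2OC[C@H]1C2(C)C
F3 | step 9 | methyl ketone lactol (enol silane of 11 cleaved) | CC1(C)C(O)OC[C@@H]1[C@@](/C=C/I)(CO[Si](C)(C)C(C)(C)C)C(C)=O
F4 | step 9 | 6‑{[(tert‑butyldimethylsilyl)oxy]methyl}‑5‑(hydroxymethyl)‑6‑[(E)‑2‑iodoethenyl]‑4,4‑dimethylcyclohex‑2‑en‑1‑one | CC(C)(C)[Si](C)(C)OC[C@@]1(/C=C/I)C(=O)C=CC(C)(C)[C@@H]1CO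
F5 | step 7 | vinyl alcohol (analogue of 9 with CH=CH2 in place of CH=CHI) | N#CC(C)(C)[C@H](CO)[C@@](C=C)(CO[Si](C)(C)C(C)(C)C)C(=C)O[Si](C)(C)C(C)(C)C
F6 | step 7 | vinyl lactol (analogue of 11 with CH=CH2) | CC1(C)C(O)OC[C@@H]1[C@@](C=C)(CO[Si](C)(C)C(C)(C)C)C(=C)O[Si](C)(C)C(C)(C)C
F7 | step 7 | 2‑{[(tert‑butyldimethylsilyl)oxy]methyl}‑2‑ethenyl‑8,8‑dimethyl‑6‑oxabicyclo[3.2.1]octan‑3‑one | CC(C)(C)[Si](C)(C)OC[C@@]1(C=C)C(=O)C[C@@H]2OC[C@H]1C2(C)C
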